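The numbers of this flask were drawn at random within sensible limits; the flask was simulated.

Take the second as your unit: in each one the feed brings 6.67 mM s⁻¹ of starting material into the flask, and you want to know how much of it is still free when the feed ends.

starting material 0.10 M (fed, over 15 s); acid 1.00 mM; protic impurity 0.0300 M; time 15 s

* part of the starting material that has reacted at 15 s
* pH of the solution at 15 s

- acid is the free proton; pH is minus the decimal logarithm of its molar concentration
- percentages count the starting material that a species holds: one idle adduct counts as two
- target is meant together with its idle adduct
- what has gone from starting material into another species counts as reacted, even if it can come back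
- in an amount of target, one idle adduct counts as one target
- run time (flask): 15 s

    starting material → weak acid + target (k1 = 0.0022 s⁻¹)
    starting material ⇌ dormant form (K2 = 2.6, k2 = 0.16 s⁻¹)
    starting material + target ⇌ idle adduct, settled at all times (K3 = 6.0 L mol⁻¹)
    weak acid ⇌ conjugate base + acid, settled at all times (K4 = 1.6 × 10⁻⁹ M)
    starting material + protic impurity → quenched substrate (k5 = 0.69 L mol⁻¹ s⁻¹)
    starting material + acid → weak acid + acid + target (k6 = 880 L mol⁻¹ s⁻¹)

I would compare two times. Acid is handed back by the step it carries, so its concentration stands still and that step is pseudo-first-order, at 0.880 s⁻¹. The weak acid can add at most 1.60 × 10⁻⁷ M of protons, far less than the charge of acid, so I expect pH 3.00.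

Add the forward step to the dormant form, 0.16 s⁻¹, the protic impurity, 0.0207 s⁻¹, and the uncatalysed step, 0.0022 s⁻¹. The inverse of that sum is τ = 0.941 s, the lifetime of a free molecule of starting material. The other time is the dosing time, t = 15 s.

Because τ is shorter than t by a factor of 15.9, free starting material keeps pace with the feed and stands at feed times τ. Its share of the charge is then τ/t = 6.27%. Whatever has left the free form counts as reacted, so I commit to 93.7%. The dormant form gives back at 0.0615 s⁻¹, slower than it takes, and I dropped that return, so my free share should run low.

The forecast gave 93.4% (from 92.8% to 94%) and pH 3, with the ground “Only free starting material counts as unreacted”. The simulation gives 93.4% reacted at pH 3.00, with 6.59% of the charge free against my 6.27%.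

The neighbour flask holds 2.5 × 10⁻⁴ M of acid instead of 1.00 mM. Its acid-carried rate falls by 0.660 s⁻¹, which stretches τ from 0.941 s to 2.48 s, still shorter than t. The same reckoning gives that flask a free share of 16.5% and 83.5% reacted. The simulated neighbour flask has 18.6% free and 81.4% reacted, and its dormant form holds 24.2% of the charge.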